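**Retrosynthetic overview**
1. 24 ⇐ silyl-protected acid 19 + isobutyric acid 20: a one-flask anti-acyloxylactonisation across C5=C6 makes the lactone C6–O and the ester C5–O bonds (key C–O step, new), then desilylation.
2. 19 ⇐ diene 17: ring-closing metathesis (C5=C6) closes the cycloheptene.
3. 17 ⇐ Weinreb amide 11: crotonoyl-anion equivalent from 12, then chelation-controlled vinyl addition sets C1.
4. 11 ⇐ aldehyde 8 + propionimide 9: Evans syn-aldol sets C9 and C10.
5. 8 ⇐ lactone 3 ⇐ 1 + 2: Rh-catalysed asymmetric vinyl addition sets C7. Ring order: δ-lactone of 1 opened, cycloheptene by metathesis, α-methylene-γ-lactone last by C–O bond formation.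

Assumption: atom labels C1–C15 follow sesquiterpene-lactone numbering (C1 tertiary carbinol, C2 ketone, C5 ester carbon, C6 lactone O–CH, C7 ring-fusion CH, C9 secondary carbinol, C10 methyl-bearing carbon, C12 lactone carbonyl).
Assumption: 12 is taken from the commercial E/Z mixture of 1-methoxybuta-1,3-diene, used in excess; the (Z)-isomer is the one that is α-lithiated.

**Route**

Step 1
Reactants: 1 5,6-dihydro-2H-pyran-2-one; 2 potassium vinyltrifluoroborate
Product: 3 (4S)-4-ethenyloxan-2-one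
Conditions: [Rh(cod)2]BF4 (3 mol %; cod = cycloocta-1,5-diene), (S)-BINAP (3.3 mol %), toluene/H2O 10:1, 100 °C
Reagents that add atoms: none
Why: Hayashi–Miyaura-type rhodium-catalysed asymmetric 1,4-addition of the vinyl group to the s-trans-locked unsaturated lactone, in which the (S)-BINAP complex is expected to expose the same enone face as in additions to cyclohex-2-enone and so sets C7 as the (4S)-lactone.

Step 2
Reactants: 3 (4S)-4-ethenyloxan-2-one
Product: 6 (4R)-4-ethenyl-3-methylideneoxan-2-one, via Mannich base 4 (not isolated), via methiodide 5 (not isolated)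
Conditions: LiN(iPr)2, THF, −78 °C; CH2=NMe2+ I−, −78 → 0 °C; then MeI, MeOH, rt; then aq. NaHCO3, CH2Cl2, rt
Reagents that add atoms: Eschenmoser's salt (N,N-dimethylmethyleneiminium iodide), C=[N+](C)C.[I-]
Why: α-Methylenation by Mannich reaction of the lactone lithium enolate, N-methylation and Hofmann-type β-elimination, which does not touch the C7 stereocentre (its descriptor changes from S to R by priority only).

Step 3
Reactants: 6 (4R)-4-ethenyl-3-methylideneoxan-2-one
Product: 8 methyl (3R)-3-ethenyl-2-methylidene-5-oxopentanoate, via hydroxy ester 7 (not isolated)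
Conditions: MeOH, Amberlyst-15 (cat.), rt; filter, concentrate cold; then Dess–Martin periodinane, CH2Cl2, 0 °C → rt
Reagents that add atoms: methanol, CO
Why: Acid-catalysed ring-opening transesterification of the δ-lactone in excess methanol followed directly by Dess–Martin oxidation of the liberated primary alcohol, so that the hydroxy ester cannot relactonise.

Step 4
Reactants: 8 methyl (3R)-3-ethenyl-2-methylidene-5-oxopentanoate; 9 (4S)-4-benzyl-3-propanoyl-1,3-oxazolidin-2-one
Product: 10 methyl (3R,5R,6S)-7-[(4S)-4-benzyl-2-oxo-1,3-oxazolidin-3-yl]-3-ethenyl-5-hydroxy-6-methyl-2-methylidene-7-oxoheptanoate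
Conditions: 9, Bu2BOTf, iPr2NEt, CH2Cl2, 0 °C; then 8, −78 → 0 °C; pH 7 buffer, MeOH, 30% H2O2
Reagents that add atoms: none
Why: Evans syn-aldol reaction of the (Z)-boron enolate through a Zimmerman–Traxler chair in which the (S)-benzyl auxiliary dictates C10 (S) and C9 (R) regardless of the remote C7 centre.

Step 5
Reactants: 10 methyl (3R,5R,6S)-7-[(4S)-4-benzyl-2-oxo-1,3-oxazolidin-3-yl]-3-ethenyl-5-hydroxy-6-methyl-2-methylidene-7-oxoheptanoate
Product: 11 methyl (3R,5R,6S)-3-ethenyl-5-hydroxy-7-[methoxy(methyl)amino]-6-methyl-2-methylidene-7-oxoheptanoate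
Conditions: MeNHOMe·HCl, AlMe3, CH2Cl2, −15 → 0 °C; aq. HCl work-up
Reagents that add atoms: N,O-dimethylhydroxylamine hydrochloride, CNOC.Cl
Why: Weinreb transamidation of the imide by the aluminium amide, accelerated by the free β-hydroxyl so that the hindered conjugated methyl ester is left alone at 0 °C and the auxiliary is recovered.

Step 6
Reactants: 11 methyl (3R,5R,6S)-3-ethenyl-5-hydroxy-7-[methoxy(methyl)amino]-6-methyl-2-methylidene-7-oxoheptanoate; 12 (1Z)-1-methoxybuta-1,3-diene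
Product: 13 methyl (3R,5R,6S,8Z)-3-ethenyl-5-hydroxy-8-methoxy-6-methyl-2-methylidene-7-oxoundeca-8,10-dienoate
Conditions: 12 (3 equiv), tBuLi (2.5 equiv), THF, −78 → −40 °C; then 11, −78 °C, 1 h; H2O at −78 °C
Reagents that add atoms: none
Why: Weinreb ketone synthesis with the α-lithiated dienyl ether (a crotonoyl-anion equivalent), where the first equivalent forms the C9 alkoxide and the second adds to the amide to give a stable chelated tetrahedral intermediate, while at −78 °C the hindered 2-alkylacrylate ester should not be attacked and the alkoxide should not lactonise.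

Step 7
Reactants: 13 methyl (3R,5R,6S,8Z)-3-ethenyl-5-hydroxy-8-methoxy-6-methyl-2-methylidene-7-oxoundeca-8,10-dienoate; 14 vinylmagnesium bromide
Product: 16 methyl (3R,5R,6S,7R,9E)-3,7-diethenyl-5,7-dihydroxy-6-methyl-2-methylidene-8-oxoundec-9-enoate, via dienyl ether 15 (not isolated)
Conditions: CH2=CHMgBr (4 equiv), CH2Cl2/THF, −78 °C; then 1 M aq. HCl, THF, 0 °C, 15 min
Reagents that add atoms: water, O
Why: Chelation-controlled Grignard 1,2-addition (Cram-chelate model) in which magnesium bridges the C9 alkoxide and the ketone oxygen so that vinyl enters anti to the C10 methyl group and sets C1 (7R), followed by acid hydrolysis of the 2-methoxydiene to the conjugated (E)-enone.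

Step 8
Reactants: 16 methyl (3R,5R,6S,7R,9E)-3,7-diethenyl-5,7-dihydroxy-6-methyl-2-methylidene-8-oxoundec-9-enoate
Product: 17 methyl (3R,5R,6S,7R,9E)-5-[(tert-butyldimethylsilyl)oxy]-3,7-diethenyl-7-hydroxy-6-methyl-2-methylidene-8-oxoundec-9-enoate
Conditions: tBuMe2SiCl, imidazole, DMF, rt
Reagents that add atoms: tert-butyldimethylsilyl chloride, CC(C)(C)[Si](C)(C)Cl
Why: Selective silylation of the secondary C9 hydroxyl (the hindered tertiary α-ketol hydroxyl does not react with the silyl chloride), which masks the only hydroxyl that could later attack C5 or C6 across the ring and also blocks δ-lactonisation.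

Step 9
Reactants: 17 methyl (3R,5R,6S,7R,9E)-5-[(tert-butyldimethylsilyl)oxy]-3,7-diethenyl-7-hydroxy-6-methyl-2-methylidene-8-oxoundec-9-enoate
Product: 18 methyl 2-[(1R,4R,5S,6R)-4-[(2E)-but-2-enoyl]-6-[(tert-butyldimethylsilyl)oxy]-4-hydroxy-5-methylcyclohept-2-en-1-yl]prop-2-enoate
Conditions: second-generation Hoveyda–Grubbs catalyst RuCl2(=CH-C6H4-2-OiPr)(H2IMes) (5 mol %), CH2Cl2 (2 mM), 40 °C
Reagents that add atoms: none
Why: Ring-closing metathesis of the two monosubstituted vinyl groups to the cis-cycloheptene, helped by the quaternary C1 centre, while the 1,1-disubstituted acrylate and the electron-poor enone alkene react much more slowly.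

Step 10
Reactants: 18 methyl 2-[(1R,4R,5S,6R)-4-[(2E)-but-2-enoyl]-6-[(tert-butyldimethylsilyl)oxy]-4-hydroxy-5-methylcyclohept-2-en-1-yl]prop-2-enoate
Product: 19 2-[(1R,4R,5S,6R)-4-[(2E)-but-2-enoyl]-6-[(tert-butyldimethylsilyl)oxy]-4-hydroxy-5-methylcyclohept-2-en-1-yl]prop-2-enoic acid
Conditions: Me3SnOH, ClCH2CH2Cl, 70 °C; dilute aq. HCl wash
Reagents that add atoms: trimethyltin hydroxide, C[Sn](C)(C)O
Why: Mild tin hydroxide-mediated methyl ester cleavage (acyl substitution) that leaves the enone, the tertiary α-ketol and the silyl ether intact.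

Step 11
Reactants: 19 2-[(1R,4R,5S,6R)-4-[(2E)-but-2-enoyl]-6-[(tert-butyldimethylsilyl)oxy]-4-hydroxy-5-methylcyclohept-2-en-1-yl]prop-2-enoic acid; 20 2-methylpropanoic acid
Product: 24 (3aS,5R,6S,7S,8S,8aR)-7-[(2E)-but-2-enoyl]-5,7-dihydroxy-6-methyl-3-methylidene-2-oxooctahydro-2H-cyclohepta[b]furan-8-yl 2-methylpropanoate, via iodolactone 21 (not isolated), via epoxy lactone 22 (not isolated), via silyl ether 23 (not isolated)
Conditions: 20 (10 equiv), Ag2O (1.2 equiv), I2 (1.05 equiv), 4 Å MS, CH2Cl2, −20 °C → rt, dark, then 40 °C; filter; then HF·pyridine, MeCN, 0 °C → rt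
Reagents that add atoms: none
Why: Proposed new method: a hydroxyl-relayed Prévost-type anti-acyloxylactonisation, in which isobutyryl hypoiodite (from I2 and silver isobutyrate made in the flask) forms the iodonium ion on the alkene face opposite the C7 side chain, the carboxylate closes 5-exo at C6 to the cis-fused lactone with iodine anti at C5, a second silver ion then removes iodide with backside participation of the antiperiplanar tertiary C1 hydroxyl to give the C1/C5 epoxide, and isobutyric acid opens this α,β-epoxy ketone at its non-quaternary β-carbon C5 with inversion, so that C6 (8aR) and C5 (8S) follow stereospecifically from C7 and C1 before fluoride removes the silyl group; the closest known reactions are iodolactonisation, the Prévost trans-diacyloxylation of alkenes (there an ester carbonyl, not a hydroxyl, relays the second substitution), silver-assisted closure of iodohydrins to epoxides and the acidolysis of epoxides.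

**Compound list**

1 | 5,6-dihydro-2H-pyran-2-one | O=C1C=CCCO1 | starting material
2 | potassium vinyltrifluoroborate | C=C[B-](F)(F)F.[K+] | starting material
3 | (4S)-4-ethenyloxan-2-one | O=C1C[C@@H](C=C)CCO1 | intermediate
4 | (3S,4R)-3-[(dimethylamino)methyl]-4-ethenyloxan-2-one (trans Mannich base) | CN(C)C[C@H]1C(=O)OCC[C@@H]1C=C | intermediate (not isolated)
5 | [(3S,4R)-4-ethenyl-2-oxooxan-3-yl]-N,N,N-trimethylmethanaminium iodide | C[N+](C)(C)C[C@H]1C(=O)OCC[C@@H]1C=C.[I-] | intermediate (not isolated)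
6 | (4R)-4-ethenyl-3-methylideneoxan-2-one | C=C1C(=O)OCC[C@@H]1C=C | intermediate
7 | methyl (3R)-3-ethenyl-5-hydroxy-2-methylidenepentanoate | C=C(C(=O)OC)[C@@H](C=C)CCO | intermediate (not isolated)
8 | methyl (3R)-3-ethenyl-2-methylidene-5-oxopentanoate | C=C(C(=O)OC)[C@@H](C=C)CC=O | intermediate
9 | (4S)-4-benzyl-3-propanoyl-1,3-oxazolidin-2-one | CCC(=O)N1C(=O)OC[C@@H]1Cc1ccccc1 | starting material
10 | methyl (3R,5R,6S)-7-[(4S)-4-benzyl-2-oxo-1,3-oxazolidin-3-yl]-3-ethenyl-5-hydroxy-6-methyl-2-methylidene-7-oxoheptanoate | C=C(C(=O)OC)[C@@H](C=C)C[C@@H](O)[C@H](C)C(=O)N1C(=O)OC[C@@H]1Cc1ccccc1 | intermediate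
11 | methyl (3R,5R,6S)-3-ethenyl-5-hydroxy-7-[methoxy(methyl)amino]-6-methyl-2-methylidene-7-oxoheptanoate | C=C(C(=O)OC)[C@@H](C=C)C[C@@H](O)[C@H](C)C(=O)N(C)OC | intermediate
12 | (1Z)-1-methoxybuta-1,3-diene | CO/C=C\C=C | starting material
13 | methyl (3R,5R,6S,8Z)-3-ethenyl-5-hydroxy-8-methoxy-6-methyl-2-methylidene-7-oxoundeca-8,10-dienoate | C=C(C(=O)OC)[C@@H](C=C)C[C@@H](O)[C@H](C)C(=O)/C(OC)=C/C=C | intermediate
14 | vinylmagnesium bromide | C=C[Mg]Br | starting material
15 | methyl (3R,5R,6S,7R,8Z)-3,7-diethenyl-5,7-dihydroxy-8-methoxy-6-methyl-2-methylideneundeca-8,10-dienoate | C=C(C(=O)OC)[C@@H](C=C)C[C@@H](O)[C@H](C)[C@@](O)(/C(OC)=C/C=C)C=C | intermediate (not isolated)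
16 | methyl (3R,5R,6S,7R,9E)-3,7-diethenyl-5,7-dihydroxy-6-methyl-2-methylidene-8-oxoundec-9-enoate | C=C(C(=O)OC)[C@@H](C=C)C[C@@H](O)[C@H](C)[C@@](O)(C(=O)/C=C/C)C=C | intermediate
17 | methyl (3R,5R,6S,7R,9E)-5-[(tert-butyldimethylsilyl)oxy]-3,7-diethenyl-7-hydroxy-6-methyl-2-methylidene-8-oxoundec-9-enoate | C=C(C(=O)OC)[C@@H](C=C)C[C@@H](O[Si](C)(C)C(C)(C)C)[C@H](C)[C@@](O)(C(=O)/C=C/C)C=C | intermediate
18 | methyl 2-[(1R,4R,5S,6R)-4-[(2E)-but-2-enoyl]-6-[(tert-butyldimethylsilyl)oxy]-4-hydroxy-5-methylcyclohept-2-en-1-yl]prop-2-enoate | C=C(C(=O)OC)[C@@H]1C[C@@H](O[Si](C)(C)C(C)(C)C)[C@H](C)[C@@](O)(C(=O)/C=C/C)C=C1 | intermediate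
19 | 2-[(1R,4R,5S,6R)-4-[(2E)-but-2-enoyl]-6-[(tert-butyldimethylsilyl)oxy]-4-hydroxy-5-methylcyclohept-2-en-1-yl]prop-2-enoic acid | C=C(C(=O)O)[C@@H]1C[C@@H](O[Si](C)(C)C(C)(C)C)[C@H](C)[C@@](O)(C(=O)/C=C/C)C=C1 | intermediate
20 | 2-methylpropanoic acid (isobutyric acid) | CC(C)C(=O)O | starting material
21 | (3aS,5R,6S,7R,8S,8aR)-7-[(2E)-but-2-enoyl]-5-[(tert-butyldimethylsilyl)oxy]-7-hydroxy-8-iodo-6-methyl-3-methylideneoctahydro-2H-cyclohepta[b]furan-2-one | C=C1C(=O)O[C@@H]2[C@H]1C[C@@H](O[Si](C)(C)C(C)(C)C)[C@H](C)[C@@](O)(C(=O)/C=C/C)[C@H]2I | intermediate (not isolated)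
22 | (3aS,5R,6S,7S,8R,8aR)-7-[(2E)-but-2-enoyl]-5-[(tert-butyldimethylsilyl)oxy]-7,8-epoxy-6-methyl-3-methylideneoctahydro-2H-cyclohepta[b]furan-2-one | C=C1C(=O)O[C@@H]2[C@H]1C[C@@H](O[Si](C)(C)C(C)(C)C)[C@H](C)[C@]3(C(=O)/C=C/C)O[C@@H]32 | intermediate (not isolated)
23 | (3aS,5R,6S,7S,8S,8aR)-7-[(2E)-but-2-enoyl]-5-[(tert-butyldimethylsilyl)oxy]-7-hydroxy-6-methyl-3-methylidene-2-oxooctahydro-2H-cyclohepta[b]furan-8-yl 2-methylpropanoate | C=C1C(=O)O[C@@H]2[C@H]1C[C@@H](O[Si](C)(C)C(C)(C)C)[C@H](C)[C@@](O)(C(=O)/C=C/C)[C@H]2OC(=O)C(C)C | intermediate (not isolated)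
24 | (3aS,5R,6S,7S,8S,8aR)-7-[(2E)-but-2-enoyl]-5,7-dihydroxy-6-methyl-3-methylidene-2-oxooctahydro-2H-cyclohepta[b]furan-8-yl 2-methylpropanoate | C=C1C(=O)O[C@@H]2[C@H]1C[C@@H](O)[C@H](C)[C@@](O)(C(=O)/C=C/C)[C@H]2OC(=O)C(C)C | target

**Totals and risks**

Total step count: 11. Longest linear sequence: 11 steps (1 → 24); 2, 9, 12, 14 and 20 are bought.

Steps most likely to fail:

Step 11 (the new cascade). Silver-assisted ionisation at C5 could trigger a semipinacol shift instead of epoxide closure, and the acidolysis of the hindered epoxy ketone could be slow. The fallback uses known reactions only, sets out from 19 and comes back at 24. Iodolactonisation with I2/NaHCO3 in aqueous MeCN gives the iodolactone 21, which is isolated. K2CO3 in MeCN closes the epoxy lactone 22. Catalytic HClO4 in aqueous THF opens 22 with water at C5 to the trans-diol (3aS,5R,6S,7S,8S,8aR)-7-[(2E)-but-2-enoyl]-5-[(tert-butyldimethylsilyl)oxy]-7,8-dihydroxy-6-methyl-3-methylideneoctahydro-2H-cyclohepta[b]furan-2-one F8. Isobutyric anhydride/DMAP/pyridine acylates only the secondary C5 hydroxyl of F8 to give 23, and HF·pyridine gives 24. The ester C–O bond is then made by acylating a hydroxyl rather than by carboxylate opening of the epoxide.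

Step 7 (chelation-controlled vinyl addition). Selectivity at C1 could be low, and the free C9 alkoxide could lactonise onto the ester in steps 6 and 7. The fallback sets out from 11 and comes back at 18. Silylation (tBuMe2SiCl, imidazole, DMF) gives methyl (3R,5R,6S)-5-[(tert-butyldimethylsilyl)oxy]-3-ethenyl-7-[methoxy(methyl)amino]-6-methyl-2-methylidene-7-oxoheptanoate F4. Vinylmagnesium bromide 14 (THF, 0 °C) converts the Weinreb amide into the vinyl ketone methyl (3R,5R,6S)-5-[(tert-butyldimethylsilyl)oxy]-3-ethenyl-6-methyl-2-methylidene-7-oxonon-8-enoate F5. Ring-closing metathesis with the second-generation Hoveyda–Grubbs catalyst gives the cycloheptenone methyl 2-[(1R,5S,6R)-6-[(tert-butyldimethylsilyl)oxy]-5-methyl-4-oxocyclohept-2-en-1-yl]prop-2-enoate F6. The lithium reagent from 12 (tBuLi, THF, −78 °C) adds 1,2 to the ring ketone, expected from the face anti to the adjacent C10 methyl group, to give methyl 2-[(1R,4R,5S,6R)-6-[(tert-butyldimethylsilyl)oxy]-4-hydroxy-4-[(1Z)-1-methoxybuta-1,3-dien-1-yl]-5-methylcyclohept-2-en-1-yl]prop-2-enoate F7. Oxalic acid in wet THF hydrolyses only the dienyl ether of F7 and gives 18. C1 is then set by the ring instead of by chelation; the selectivity of this ring addition is less certain.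

Step 1 (enantioselective vinyl transfer to the lactone). Conversion or ee could be low with the vinyl boron reagent. The fallback sets out from 1 and comes back at 3. Copper-catalysed conjugate addition of vinylmagnesium bromide 14 (CuBr·SMe2 cat., THF, −40 °C) gives rac-4-ethenyloxan-2-one F1. Ring opening with (1S)-1-phenylethanamine and AlMe3 in CH2Cl2 gives the diastereomeric amides (3S)-3-ethenyl-5-hydroxy-N-[(1S)-1-phenylethyl]pentanamide F2 and (3R)-3-ethenyl-5-hydroxy-N-[(1S)-1-phenylethyl]pentanamide F3, which are separated by crystallisation or chromatography. Heating F2 with TsOH in toluene relactonises it to 3.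

**Further compounds**

F1 | step 1 | rac-4-ethenyloxan-2-one | O=C1CC(C=C)CCO1
F2 | step 1 | (3S)-3-ethenyl-5-hydroxy-N-[(1S)-1-phenylethyl]pentanamide | O=C(C[C@@H](C=C)CCO)N[C@@H](C)c1ccccc1
F3 | step 1 | (3R)-3-ethenyl-5-hydroxy-N-[(1S)-1-phenylethyl]pentanamide | O=C(C[C@H](C=C)CCO)N[C@@H](C)c1ccccc1
F4 | step 7 | methyl (3R,5R,6S)-5-[(tert-butyldimethylsilyl)oxy]-3-ethenyl-7-[methoxy(methyl)amino]-6-methyl-2-methylidene-7-oxoheptanoate | C=C(C(=O)OC)[C@@H](C=C)C[C@@H](O[Si](C)(C)C(C)(C)C)[C@H](C)C(=O)N(C)OC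
F5 | step 7 | methyl (3R,5R,6S)-5-[(tert-butyldimethylsilyl)oxy]-3-ethenyl-6-methyl-2-methylidene-7-oxonon-8-enoate | C=C(C(=O)OC)[C@@H](C=C)C[C@@H](O[Si](C)(C)C(C)(C)C)[C@H](C)C(=O)C=C
F6 | step 7 | methyl 2-[(1R,5S,6R)-6-[(tert-butyldimethylsilyl)oxy]-5-methyl-4-oxocyclohept-2-en-1-yl]prop-2-enoate | C=C(C(=O)OC)[C@@H]1C[C@@H](O[Si](C)(C)C(C)(C)C)[C@H](C)C(=O)C=C1
F7 | step 7 | methyl 2-[(1R,4R,5S,6R)-6-[(tert-butyldimethylsilyl)oxy]-4-hydroxy-4-[(1Z)-1-methoxybuta-1,3-dien-1-yl]-5-methylcyclohept-2-en-1-yl]prop-2-enoate | C=C(C(=O)OC)[C@@H]1C[C@@H](O[Si](C)(C)C(C)(C)C)[C@H](C)[C@@](O)(/C(OC)=C/C=C)C=C1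
F8 | step 11 | (3aS,5R,6S,7S,8S,8aR)-7-[(2E)-but-2-enoyl]-5-[(tert-butyldimethylsilyl)oxy]-7,8-dihydroxy-6-methyl-3-methylideneoctahydro-2H-cyclohepta[b]furan-2-one | C=C1C(=O)O[C@@H]2[C@H]1C[C@@H](O[Si](C)(C)C(C)(C)C)[C@H](C)[C@@](O)(C(=O)/C=C/C)[C@H]2O
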